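The C3,C4-diol diester is treated as a masked C3=C4 alkene, which exposes the δ,ε-unsaturated ketone O=C8–C7–C6–C5–C4=C3 running across the cis C5(H)/C10(CH3) junction of rings A and B. The route therefore rests on disconnecting C5–C6 while reconnecting C3–C8: an anionic oxy-Cope rearrangement forms C5–C6, closes ring B, releases ring A as the C3=C4 cyclohexene and delivers the C8 ketone, the C7 isopropyl branch and the cis ring fusion in a single operation. Its precursor is an enantiopure 4,6-dimethylbicyclo[2.2.2]oct-5-en-2-ol bearing a 3-methylbut-1-en-2-yl group on the carbinol carbon, syn to the alkene bridge; its methyl-bearing bridgehead becomes C10.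

Key step: step 11

Remark on numbering: the decalins carry eudesmane numbering, β is the face of the C10 methyl group and α the opposite face.
Remark on step 4: the hydride is taken to come from NADPH that the yeast regenerates by fermenting the sucrose, which ends as ethanol and CO2.
Remark on C7: this centre is not controlled at the ketone protonation in step 11, so compounds 20–22 are written as C7 epimer mixtures and C7 is fixed in step 12.

Step 1
Reactants: 1 3-methylcyclohex-2-en-1-one; 2 allyltrimethylsilane
Product: 3 3-allyl-3-methylcyclohexan-1-one (racemic)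
Conditions: TiCl4, CH2Cl2, −78 °C; then H2O
Reagents that add atoms: none
Why: Hosomi–Sakurai conjugate allylation, in which TiCl4 activates the enone and the allylsilane adds to the β,β-disubstituted carbon, builds the quaternary carbon (future C10); the centre is racemic here and loses its stereogenicity in 5.

Step 2
Reactants: 3 3-allyl-3-methylcyclohexan-1-one
Product: 4 2-(1-methyl-3-oxocyclohexyl)acetic acid (racemic)
Conditions: RuCl3·xH2O (cat.), NaIO4, EtOAc/MeCN/H2O, rt
Reagents that add atoms: sodium periodate [Na+].[O-]I(=O)(=O)=O; water O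
Why: RuO4-catalysed oxidative cleavage of the terminal alkene goes through the aldehyde to the acid and so turns the allyl group into the acetic acid arm, while the saturated ketone is inert to the oxidant.

Step 3
Reactants: 4 2-(1-methyl-3-oxocyclohexyl)acetic acid
Product: 5 4-methylbicyclo[2.2.2]octane-2,6-dione (achiral)
Conditions: polyphosphoric acid, AcOH, 100 °C
Reagents that add atoms: none
Why: Acid-mediated intramolecular C-acylation of the ketone enol (Claisen-type cyclisation) can close only from the α′ methylene in a six-membered mode, because the α carbon next to the quaternary centre would have to form a four-membered ring, so the temporary C3–C8 bond and the mirror-symmetric dione result.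

Step 4
Reactants: 5 4-methylbicyclo[2.2.2]octane-2,6-dione
Product: 6 (1R,4S,6S)-6-hydroxy-4-methylbicyclo[2.2.2]octan-2-one (hydroxyl on the side of the keto bridge)
Conditions: baker's yeast (Saccharomyces cerevisiae), sucrose, H2O, 30 °C
Reagents that add atoms: none
Why: Desymmetrising enzymatic carbonyl reduction, well established for bicyclo[2.2.2]octane-2,6-diones, should deliver hydride in the Prelog sense to one of the two enantiotopic carbonyl groups; this sets both bridgeheads (1R,4S) and thereby the future C10, while the 6S carbinol centre is only temporary.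

Step 5
Reactants: 6 (1R,4S,6S)-6-hydroxy-4-methylbicyclo[2.2.2]octan-2-one
Product: 7 (1R,4S,6S)-4-methylspiro[bicyclo[2.2.2]octane-2,2'-[1,3]dioxolan]-6-ol (ethylene ketal of 6)
Conditions: HOCH2CH2OH, PPTS (cat.), benzene, reflux, Dean–Stark
Reagents that add atoms: ethylene glycol OCCO
Why: Acid-catalysed ketalisation with azeotropic removal of water masks the surviving ketone (the future C8 carbonyl) so that the two former carbonyl positions stay distinguishable; the weak pyridinium acid should spare the β-ketol from retro-aldol opening and no stereocentre is touched.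

Step 6
Reactants: 7 (1R,4S,6S)-4-methylspiro[bicyclo[2.2.2]octane-2,2'-[1,3]dioxolan]-6-ol
Product: 8 (1R,4S)-4-methylspiro[bicyclo[2.2.2]octane-2,2'-[1,3]dioxolan]-6-one
Conditions: n-Pr4N[RuO4] (cat.), NMO, 4 Å MS, CH2Cl2, rt
Reagents that add atoms: none
Why: Ley–Griffith oxidation under neutral anhydrous conditions converts the carbinol into the ketone without loosening the ketal, whose position now alone carries the absolute configuration.

Step 7
Reactants: 8 (1R,4S)-4-methylspiro[bicyclo[2.2.2]octane-2,2'-[1,3]dioxolan]-6-one
Product: 10 (1R,4R)-4-methylspiro[bicyclo[2.2.2]oct-5-ene-2,2'-[1,3]dioxolan]-6-yl trifluoromethanesulfonate, via potassium enolate 9 (not isolated)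
Conditions: KN(SiMe3)2, THF, −78 °C; then PhNTf2, −78 → 0 °C
Reagents that add atoms: N-phenylbis(trifluoromethanesulfonimide) O=S(=O)(N(c1ccccc1)S(=O)(=O)C(F)(F)F)C(F)(F)F
Why: Enolate formation and O-sulfonylation (enol triflate synthesis) can give a single regioisomer because the ketone enolises only toward C5, the other α carbon being the bridgehead C1 (Bredt's rule).

Step 8
Reactants: 10 (1R,4R)-4-methylspiro[bicyclo[2.2.2]oct-5-ene-2,2'-[1,3]dioxolan]-6-yl trifluoromethanesulfonate
Product: 12 (1R,4R)-4,6-dimethylbicyclo[2.2.2]oct-5-en-2-one, via ketal-protected methyl alkene 11 (not isolated)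
Conditions: MeZnCl, Pd(PPh3)4 (cat.), THF, 50 °C; then 2 M HCl, THF, rt
Reagents that add atoms: methylzinc chloride C[Zn]Cl; water O
Why: Negishi cross-coupling of the alkenyl triflate under zerovalent palladium catalysis installs the future C4 methyl group and the acidic work-up hydrolyses the dioxolane; the β,γ-enone cannot slip into conjugation since that would need a bridgehead double bond, and both stereocentres are untouched.

Step 9
Reactants: 13 3-methylbutan-2-one
Product: 14 3-methylbutan-2-one 2,4,6-triisopropylbenzenesulfonylhydrazone (E isomer, sulfonamide anti to the isopropyl group)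
Conditions: 2,4,6-(i-Pr)3C6H2SO2NHNH2, MeOH, HCl (cat.), rt
Reagents that add atoms: 2,4,6-triisopropylbenzenesulfonyl hydrazide CC(C)c1cc(C(C)C)c(S(=O)(=O)NN)c(C(C)C)c1
Why: Simple hydrazone condensation, in which the sulfonamide nitrogen settles anti to the isopropyl group and so later directs deprotonation to the methyl side.

Step 10
Reactants: 12 (1R,4R)-4,6-dimethylbicyclo[2.2.2]oct-5-en-2-one; 14 3-methylbutan-2-one 2,4,6-triisopropylbenzenesulfonylhydrazone
Product: 17 (1R,2S,4R)-4,6-dimethyl-2-(3-methylbut-1-en-2-yl)bicyclo[2.2.2]oct-5-en-2-ol (alkenyl group syn to the C5=C6 bridge), via alkenyllithium 15 (not isolated), via alkenylcerium dichloride 16 (not isolated)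
Conditions: 14, n-BuLi (2 equiv), THF/TMEDA, −78 → 0 °C; CeCl3, −78 °C; then 12, −78 °C; aq. NH4Cl
Reagents that add atoms: none
Why: Shapiro reaction (the dianion loses sulfinate and N2 to give the less substituted alkenyllithium) followed by transmetalation to the weakly basic organocerium and 1,2-addition, which suppresses enolisation; the nucleophile should enter from the alkene-bridge face, because the hydrogens of the ethano bridge point into the opposite trajectory whereas the C6 methyl lies in the alkene plane, and this sets C2 as 2S.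

Step 11
Reactants: 17 (1R,2S,4R)-4,6-dimethyl-2-(3-methylbut-1-en-2-yl)bicyclo[2.2.2]oct-5-en-2-ol
Product: 20 (4aS,8aR)-5,8a-dimethyl-3-(propan-2-yl)-3,4,4a,7,8,8a-hexahydronaphthalen-2(1H)-one (cis-fused 5βH-eudesm-3-en-8-one; C7 epimers), via potassium alkoxide 18 (not isolated), via potassium enolate 19 (not isolated)
Conditions: KH, 18-crown-6, THF, 0 → 50 °C; then AcOH, −78 °C
Reagents that add atoms: none
Why: KH with the crown ether gives the free potassium alkoxide, whose negative charge weakens the adjacent C2–C1 bond, so the 1,5-diene CH2=C(i-Pr)–C2–C1–C6(CH3)=C5 undergoes a concerted suprafacial [3,3] shift through the boat-like six-centre transition state imposed by the cage, breaking C1–C2 (C8–C3 in eudesmane numbering) and joining the alkenyl CH2 to C5 (C6–C5). This is the anionic oxy-Cope rearrangement, which is well documented for 2-alkenylbicyclo[2.2.2]oct-5-en-2-olates and is made irreversible by formation of the C7=C8 enolate. Ring B closes as a six-membered ring by this sigmatropic C5–C6 bond formation, while ring A is released from the cage as the C3=C4 cyclohexene. The one lasting new stereocentre, C5, is controlled by the methyl-bearing bridgehead (C10): the alkenyl terminus can reach C5 only on the face of the alkene bridge that looks at the carbinol bridge, so H5 and the C10 methyl end up cis and no trans-fused product can form. C7 arises on protonation of the enolate and is not relied upon. The step needs the alkenyl group syn to the alkene bridge, which step 10 secures, and needs no regiochemical choice because the rigid bicycle offers a single 1,5-diene.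

Step 12
Reactants: 20 cis-fused 5βH-eudesm-3-en-8-one (C7 epimers)
Product: 23 (3R,4S,5S,7R,10R)-3α,4α-dihydroxy-5βH-eudesman-8-one, via iodo acetate 21 (not isolated), via hydroxy acetate 22 (not isolated)
Conditions: I2, AgOAc, AcOH, rt; AcOH/H2O, 90 °C; then NaOMe, MeOH, 40 °C
Reagents that add atoms: silver acetate CC(=O)[O-].[Ag+]
Why: Woodward cis-hydroxylation followed by methanolysis: iodine should add to the β face (the face of H5 and the C10 methyl, ring B screening the α face), acetate opens the iodonium ion anti at tertiary C4, the acetate carbonyl then displaces the C3 iodide from the α side with silver assistance and water cleaves the acetoxonium ion, so both oxygens come from one acetate and stand α (3R,4S); NaOMe removes the acetyl group whichever oxygen carries it and equilibrates C7 through the enolate to the equatorial β-isopropyl epimer (7R), strongly preferred because the saturated ring A keeps the C4 methyl equatorial to avoid a 1,3-diaxial clash with the C10 methyl and so locks the conformer in which a 7α-isopropyl group would be axial and syn to C4.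

Step 13
Reactants: 23 (3R,4S,5S,7R,10R)-3α,4α-dihydroxy-5βH-eudesman-8-one; 24 angelic acid
Product: 26 (3R,4S,5S,7R,10R)-4α-hydroxy-8-oxo-5βH-eudesman-3α-yl (Z)-2-methylbut-2-enoate, via mixed anhydride 25 (not isolated)
Conditions: 24, 2,4,6-Cl3C6H2COCl, Et3N, toluene, rt; then 23, 80 °C
Reagents that add atoms: none
Why: Mixed-anhydride esterification of Yamaguchi type run without a nucleophilic catalyst, conditions under which the Z double bond of the angeloyl unit is retained; only the secondary equatorial 3α-hydroxyl should react because the axial tertiary 4α-hydroxyl is too hindered, and no stereocentre changes.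

Step 14
Reactants: 26 (3R,4S,5S,7R,10R)-4α-hydroxy-8-oxo-5βH-eudesman-3α-yl (Z)-2-methylbut-2-enoate
Product: 27 (3R,4S,5S,7R,10R)-4α-acetoxy-8-oxo-5βH-eudesman-3α-yl (Z)-2-methylbut-2-enoate (target CNP0322180.1)
Conditions: Ac2O, Sc(OTf)3 (cat.), MeCN, −20 °C
Reagents that add atoms: acetic anhydride CC(=O)OC(C)=O
Why: Lewis-acid-catalysed acetylation, a method that acylates hindered tertiary alcohols at low temperature by O-acyl transfer without ionising the C4–O bond, so C4 keeps its configuration and neither the angelate geometry nor C7 is exposed to base.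

Compound list
1 | 3-methylcyclohex-2-en-1-one | CC1=CC(=O)CCC1 | starting material
2 | allyltrimethylsilane | C=CC[Si](C)(C)C | starting material
3 | 3-allyl-3-methylcyclohexan-1-one (racemic) | C=CCC1(C)CCCC(=O)C1 | intermediate
4 | 2-(1-methyl-3-oxocyclohexyl)acetic acid (racemic) | CC1(CC(=O)O)CCCC(=O)C1 | intermediate
5 | 4-methylbicyclo[2.2.2]octane-2,6-dione (achiral) | CC12CCC(C(=O)C1)C(=O)C2 | intermediate
6 | (1R,4S,6S)-6-hydroxy-4-methylbicyclo[2.2.2]octan-2-one | C[C@]12CC[C@H]([C@@H](O)C1)C(=O)C2 | intermediate
7 | (1R,4S,6S)-4-methylspiro[bicyclo[2.2.2]octane-2,2'-[1,3]dioxolan]-6-ol | C[C@]12CC[C@H]([C@@H](O)C1)C1(OCCO1)C2 | intermediate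
8 | (1R,4S)-4-methylspiro[bicyclo[2.2.2]octane-2,2'-[1,3]dioxolan]-6-one | C[C@]12CC[C@H](C(=O)C1)C1(OCCO1)C2 | intermediate
9 | potassium enolate of 8 (C5=C6 enolate) | C[C@]12CC[C@H](C([O-])=C1)C1(OCCO1)C2.[K+] | intermediate (not isolated)
10 | (1R,4R)-4-methylspiro[bicyclo[2.2.2]oct-5-ene-2,2'-[1,3]dioxolan]-6-yl trifluoromethanesulfonate | C[C@]12CC[C@H](C(OS(=O)(=O)C(F)(F)F)=C1)C1(OCCO1)C2 | intermediate
11 | (1R,4R)-4,6-dimethylspiro[bicyclo[2.2.2]oct-5-ene-2,2'-[1,3]dioxolane] | C[C@]12CC[C@H](C(C)=C1)C1(OCCO1)C2 | intermediate (not isolated)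
12 | (1R,4R)-4,6-dimethylbicyclo[2.2.2]oct-5-en-2-one | C[C@]12CC[C@H](C(C)=C1)C(=O)C2 | intermediate
13 | 3-methylbutan-2-one | CC(C)C(C)=O | starting material
14 | 3-methylbutan-2-one 2,4,6-triisopropylbenzenesulfonylhydrazone (E) | CC(C)/C(C)=N/NS(=O)(=O)c1c(C(C)C)cc(C(C)C)cc1C(C)C | intermediate
15 | (3-methylbut-1-en-2-yl)lithium | [Li]C(=C)C(C)C | intermediate (not isolated)
16 | dichloro(3-methylbut-1-en-2-yl)cerium | Cl[Ce](Cl)C(=C)C(C)C | intermediate (not isolated)
17 | (1R,2S,4R)-4,6-dimethyl-2-(3-methylbut-1-en-2-yl)bicyclo[2.2.2]oct-5-en-2-ol, alkenyl syn to the alkene bridge | C[C@]12CC[C@H](C(C)=C1)[C@](O)(C(=C)C(C)C)C2 | intermediate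
18 | potassium alkoxide of 17 | C[C@]12CC[C@H](C(C)=C1)[C@]([O-])(C(=C)C(C)C)C2.[K+] | intermediate (not isolated)
19 | potassium C7=C8 enolate of 20 (cis-fused, 5S,10R) | CC1=CCC[C@]2(C)CC([O-])=C(C(C)C)C[C@H]12.[K+] | intermediate (not isolated)
20 | (4aS,8aR)-5,8a-dimethyl-3-(propan-2-yl)-3,4,4a,7,8,8a-hexahydronaphthalen-2(1H)-one = (5S,10R)-5βH-eudesm-3-en-8-one, C7 epimer mixture | CC1=CCC[C@]2(C)CC(=O)C(C(C)C)C[C@H]12 | intermediate
21 | 4α-acetoxy-3β-iodo-5βH-eudesman-8-one, C7 epimer mixture | I[C@H]1CC[C@]2(C)CC(=O)C(C(C)C)C[C@@H]2[C@]1(C)OC(C)=O | intermediate (not isolated)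
22 | 4α-acetoxy-3α-hydroxy-5βH-eudesman-8-one, C7 epimer mixture | O[C@@H]1CC[C@]2(C)CC(=O)C(C(C)C)C[C@@H]2[C@]1(C)OC(C)=O | intermediate (not isolated)
23 | (3R,4S,5S,7R,10R)-3α,4α-dihydroxy-5βH-eudesman-8-one | O[C@@H]1CC[C@]2(C)CC(=O)[C@@H](C(C)C)C[C@@H]2[C@]1(C)O | intermediate
24 | angelic acid, (Z)-2-methylbut-2-enoic acid | C/C=C(/C)C(=O)O | starting material
25 | (Z)-2-methylbut-2-enoic 2,4,6-trichlorobenzoic anhydride | C/C=C(/C)C(=O)OC(=O)c1c(Cl)cc(Cl)cc1Cl | intermediate (not isolated)
26 | (3R,4S,5S,7R,10R)-4α-hydroxy-8-oxo-5βH-eudesman-3α-yl (Z)-2-methylbut-2-enoate | C/C=C(/C)C(=O)O[C@@H]1CC[C@]2(C)CC(=O)[C@@H](C(C)C)C[C@@H]2[C@]1(C)O | intermediate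
27 | (3R,4S,5S,7R,10R)-4α-acetoxy-8-oxo-5βH-eudesman-3α-yl (Z)-2-methylbut-2-enoate, CNP0322180.1 | C/C=C(/C)C(=O)O[C@@H]1CC[C@]2(C)CC(=O)[C@@H](C(C)C)C[C@@H]2[C@]1(C)OC(C)=O | target

Total step count: 14. Longest linear sequence: 13 steps (steps 1–8 and 10–14, from 3-methylcyclohex-2-en-1-one); step 9 is a one-step side branch.

Steps most likely to fail

Step 12. The electrophilic iodine may go to the ring B (α) face of one or both C7 epimers. Loss of a proton from the C4 cation, or iodination of the ketone enol, may also derail the anti opening and the acetate participation. In either case the oxygens would reach the β face or would not arrive as a cis pair. OsO4 adds both oxygens to the face that the electrophile itself prefers and is therefore the stereochemical complement. If the α face proves the more open one, alkene 20 would be treated with OsO4 (cat.) and NMO in acetone/water to give 3α,4α-dihydroxy-5βH-eudesman-8-one as a C7 epimer mixture F1. NaOMe in MeOH would then equilibrate C7, and the route is rejoined at 23.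

Step 14. Acylation of the hindered axial tertiary hydroxyl may be slow, so that acid-promoted 1,2-migration of the angeloyl group, loss of water from C4 or enol acetate formation at C8 compete. The fallback places the acetate before the angelate by stereoelectronically controlled opening of a cyclic orthoester. Diol 23 with MeC(OMe)3 and PPTS would give the 3α,4α-O-(1-methoxyethylidene) orthoester F2. Brief treatment with aqueous AcOH should open it to the axial tertiary acetate with a free equatorial C3 hydroxyl, (3R,4S,5S,7R,10R)-4α-acetoxy-3α-hydroxy-5βH-eudesman-8-one F3. Acylation of F3 with the mixed anhydride 25 (toluene, 80 °C) then leads directly to 27.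

Step 13. The activated angeloyl unit may isomerise from Z to E during the long heating that the hindered C3 hydroxyl may need, which would give the tiglate. The fallback builds the Z alkene only after the ester bond exists. Diol 23 would be esterified at O3 with 2-[bis(2,2,2-trifluoroethoxy)phosphoryl]propanoic acid (DCC, DMAP) to give the 3α-yl 2-[bis(2,2,2-trifluoroethoxy)phosphoryl]propanoate F4. A Still–Gennari olefination with acetaldehyde (KN(SiMe3)2, 18-crown-6, THF, −78 °C) then forms the Z-trisubstituted enoate, and the route is rejoined at 26.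

Further compounds
F1 | step 12 | 3α,4α-dihydroxy-5βH-eudesman-8-one, C7 epimer mixture | O[C@@H]1CC[C@]2(C)CC(=O)C(C(C)C)C[C@@H]2[C@]1(C)O
F2 | step 14 | 3α,4α-O-(1-methoxyethylidene) orthoester of 23 | COC1(C)O[C@@H]2CC[C@]3(C)CC(=O)[C@@H](C(C)C)C[C@@H]3[C@]2(C)O1
F3 | step 14 | (3R,4S,5S,7R,10R)-4α-acetoxy-3α-hydroxy-5βH-eudesman-8-one | O[C@@H]1CC[C@]2(C)CC(=O)[C@@H](C(C)C)C[C@@H]2[C@]1(C)OC(C)=O
F4 | step 13 | (3R,4S,5S,7R,10R)-4α-hydroxy-8-oxo-5βH-eudesman-3α-yl 2-[bis(2,2,2-trifluoroethoxy)phosphoryl]propanoate | CC(C(=O)O[C@@H]1CC[C@]2(C)CC(=O)[C@@H](C(C)C)C[C@@H]2[C@]1(C)O)P(=O)(OCC(F)(F)F)OCC(F)(F)F
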